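The route rests on disconnecting the bond between oxolane C2 and C1 of the syringyl ring. That ring carbon lies para to the free phenol OH, with both ortho positions blocked by OMe groups, so unprotected 2,6-dimethoxyphenol can serve directly as the carbon nucleophile, while oxolane C2, an O-substituted benzylic carbon, is unmasked from a lactol acetate as a cyclic oxocarbenium ion. One Friedel–Crafts C-arylation forms the bond, sets C2 trans to the C3 methyl group and delivers the target without protecting groups. The precursor, a 2-acetoxy-oxolane bearing the veratryl group and the cis-dimethyl pair, comes in three steps from meso-2,3-dimethylsuccinic anhydride by Rh-catalysed enantioselective desymmetrisation with an arylzinc reagent.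

Key step: step 5

Numbering used throughout (as in the names of 8, 10 and 13): oxolane C2 is the carbonyl/acetal carbon that ends up carrying the syringyl ring, C3 and C4 carry the methyl groups, C5 carries the veratryl ring.

Remark (assumption): the sense of induction of t-BuPHOX in step 2 is not predicted here; the ligand antipode (both are sold) that gives 6 rather than its enantiomer is the one meant.

Step 1
Reactants: 1 meso-2,3-dimethylsuccinic acid
Product: 2 cis-2,3-dimethylsuccinic anhydride (meso)
Conditions: AcCl (neat), reflux; concentrate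
Reagents that add atoms: none
Why: Cyclodehydration of the 1,4-diacid through the mixed acetic anhydride closes the five-membered anhydride under acidic, base-free conditions, so neither α-stereocentre should enolise and the cis relationship of the methyl groups is carried over.

Step 2
Reactants: 3 4-bromo-1,2-dimethoxybenzene; 2 cis-2,3-dimethylsuccinic anhydride
Product: 6 (2R,3S)-4-(3,4-dimethoxyphenyl)-2,3-dimethyl-4-oxobutanoic acid, via aryllithium 4 (not isolated), via arylzinc triflate 5 (not isolated)
Conditions: 3, n-BuLi, THF, −78 °C; Zn(OTf)2, −78 °C → rt; then 2, [Rh(cod)Cl]2 (4 mol%), t-BuPHOX (8 mol%, antipode as in the remark), THF/DMF, 50 °C; 1 M HCl work-up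
Reagents that add atoms: none
Why: Br–Li exchange and transmetalation give a halide-free arylzinc reagent, and the Rh(I)/phosphinooxazoline-catalysed enantioselective desymmetrising cross-coupling of a meso succinic anhydride (acyl C–O oxidative addition, transmetalation, reductive elimination) should open the carbonyl next to the (S)-configured ring carbon under ligand control, so that the two untouched methyl-bearing carbons emerge as (2R,3S) and the zinc carboxylate formed prevents a second addition.

Step 3
Reactants: 6 (2R,3S)-4-(3,4-dimethoxyphenyl)-2,3-dimethyl-4-oxobutanoic acid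
Product: 8 (3R,4S,5S)-5-(3,4-dimethoxyphenyl)-3,4-dimethyloxolan-2-one, via hydroxy acid 7 (not isolated)
Conditions: L-Selectride (2.2 equiv), THF, −78 °C; then 2 M HCl, rt
Reagents that add atoms: none
Why: Felkin–Anh reduction of the α-branched aryl ketone (carboxylate formed by the first equivalent of hydride) by the bulky hydride anti to the CH(CH3)CO2Li group should give the (4S)-alcohol, and acid-induced γ-lactonisation with retention then places the aryl group trans to the C4 methyl group.

Step 4
Reactants: 8 (3R,4S,5S)-5-(3,4-dimethoxyphenyl)-3,4-dimethyloxolan-2-one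
Product: 10 (2RS,3R,4S,5S)-5-(3,4-dimethoxyphenyl)-3,4-dimethyloxolan-2-yl acetate, via aluminium hemiacetal 9 (not isolated)
Conditions: DIBAL-H (1.2 equiv), CH2Cl2, −78 °C; then pyridine, DMAP, Ac2O, −78 → 0 °C; Rochelle salt work-up
Reagents that add atoms: acetic anhydride, CC(=O)OC(C)=O
Why: Rychnovsky reductive acetylation: DIBAL-H at −78 °C should stop at the tetrahedral aluminium hemiacetal, which is acetylated in the same flask without ring opening or touching C3–C5; the anomeric mixture at C2 is of no consequence because C2 is planarised in step 5.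

Step 5
Reactants: 10 (2RS,3R,4S,5S)-5-(3,4-dimethoxyphenyl)-3,4-dimethyloxolan-2-yl acetate; 11 2,6-dimethoxyphenol
Product: 13 4-[(2R,3R,4S,5S)-5-(3,4-dimethoxyphenyl)-3,4-dimethyloxolan-2-yl]-2,6-dimethoxyphenol, via oxocarbenium ion 12 (not isolated)
Conditions: 11 (2 equiv), BF3·OEt2 (0.3 equiv), CH2Cl2, −78 → −30 °C; NaHCO3 quench at low temperature
Reagents that add atoms: none
Why: BF3 ionises the anomeric acetate of 10 to the cyclic oxocarbenium ion 12, which is attacked by C4 of 2,6-dimethoxyphenol (para to OH), and proton loss re-aromatises the ring to give 13. The closest known reaction type is the Friedel–Crafts C-arylation (aryl C-glycosylation) of lactol acetates with phenols and other electron-rich arenes. No ring is closed. The new stereocentre C2 is controlled by the ring substituents: in the envelope of 12 that keeps the C4 methyl and C5 aryl groups pseudo-equatorial, the C3 methyl group is pseudo-axial, and inside attack (Woerpel model) should occur on the face anti to both methyl groups, giving the 2,3-trans, 2,5-cis product, which is also expected to be the more stable C2 epimer should the benzylic ether re-ionise. The step needs site selectivity on the arene and mono-arylation: the OH group activates its para carbon, both ortho carbons carry OMe, and any O-alkylated acetal should re-ionise under the Lewis acid, while low temperature and only a modest excess of 11 are meant to keep 13 from ionising further.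

Compound list
1 | meso-2,3-dimethylsuccinic acid, (2R,3S)-2,3-dimethylbutanedioic acid | OC(=O)[C@H](C)[C@@H](C(=O)O)C | starting material
2 | cis-2,3-dimethylsuccinic anhydride, (3R,4S)-3,4-dimethyloxolane-2,5-dione (meso) | O=C1OC(=O)[C@H](C)[C@@H]1C | intermediate
3 | 4-bromo-1,2-dimethoxybenzene | COc1ccc(Br)cc1OC | starting material
4 | (3,4-dimethoxyphenyl)lithium | COc1ccc([Li])cc1OC | intermediate
5 | (3,4-dimethoxyphenyl)zinc trifluoromethanesulfonate | COc1ccc([Zn]OS(=O)(=O)C(F)(F)F)cc1OC | intermediate
6 | (2R,3S)-4-(3,4-dimethoxyphenyl)-2,3-dimethyl-4-oxobutanoic acid | COc1ccc(C(=O)[C@@H](C)[C@@H](C)C(=O)O)cc1OC | intermediate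
7 | (2R,3S,4S)-4-(3,4-dimethoxyphenyl)-4-hydroxy-2,3-dimethylbutanoic acid (formed as its lithium salt) | COc1ccc([C@@H](O)[C@@H](C)[C@@H](C)C(=O)O)cc1OC | intermediate
8 | (3R,4S,5S)-5-(3,4-dimethoxyphenyl)-3,4-dimethyloxolan-2-one | COc1ccc([C@H]2OC(=O)[C@H](C)[C@@H]2C)cc1OC | intermediate
9 | diisobutylaluminium (3R,4S,5S)-5-(3,4-dimethoxyphenyl)-3,4-dimethyloxolan-2-olate (aluminium hemiacetal, C2 epimers) | COc1ccc([C@H]2OC(O[Al](CC(C)C)CC(C)C)[C@H](C)[C@@H]2C)cc1OC | intermediate
10 | (2RS,3R,4S,5S)-5-(3,4-dimethoxyphenyl)-3,4-dimethyloxolan-2-yl acetate (anomeric mixture) | COc1ccc([C@H]2OC(OC(C)=O)[C@H](C)[C@@H]2C)cc1OC | intermediate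
11 | 2,6-dimethoxyphenol | COc1cccc(OC)c1O | starting material
12 | (3R,4S,5S)-5-(3,4-dimethoxyphenyl)-3,4-dimethyloxolan-2-ylium (cyclic oxocarbenium ion) | COc1ccc([C@H]2[O+]=C[C@H](C)[C@@H]2C)cc1OC | intermediate
13 | 4-[(2R,3R,4S,5S)-5-(3,4-dimethoxyphenyl)-3,4-dimethyloxolan-2-yl]-2,6-dimethoxyphenol | COc1ccc([C@H]2O[C@@H](c3cc(OC)c(O)c(OC)c3)[C@H](C)[C@@H]2C)cc1OC | target

Total step count: 5. Longest linear sequence: 5 steps (1 → 2 → 6 → 8 → 10 → 13).

Steps most likely to fail

Step 5. Three processes threaten it. The oxocarbenium ion may lose its C3 proton reversibly (enol ether formation), which would erode the cis-dimethyl relationship. The new p-hydroxybenzylic C–O bond may re-ionise and take up a second arene with ring opening. The arene may also react through a carbon ortho/para to OMe instead of the one para to OH. Fallback, setting out from lactone 8 and returning at 13: DIBAL-H (CH2Cl2, −78 °C, aqueous work-up) gives the lactol (2RS,3R,4S,5S)-5-(3,4-dimethoxyphenyl)-3,4-dimethyloxolan-2-ol F1. Commercial 4-bromo-2,6-dimethoxyphenol is benzylated (BnBr, K2CO3, DMF) to 2-(benzyloxy)-5-bromo-1,3-dimethoxybenzene F2, which with Mg in THF gives [4-(benzyloxy)-3,5-dimethoxyphenyl]magnesium bromide F3. Addition of F3 (3 equiv) to F1, which reacts through its open hydroxy-aldehyde form, makes the same aryl–carbon bond with fixed regiochemistry and should give the 1,4-diol F4 as a mixture at the new carbinol carbon. Acid-promoted cyclodehydration through the benzylic cation (cat. TsOH or BF3·OEt2, CH2Cl2, 0 °C) should close the oxolane to the benzyl ether F5 with the aryl group trans to the neighbouring methyl group. Hydrogenolysis (H2, Pd/C, EtOAc) then returns to the route at 13.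

Step 2. Discrimination between the two enantiotopic acyl C–O bonds in the oxidative addition may be insufficient, transmetalation of the electron-rich arylzinc may be sluggish, or the α-centre of the keto carboxylate may epimerise at 50 °C. Fallback, setting out from anhydride 2 and returning at 8: cinchona-alkaloid-mediated methanolysis (quinine or quinidine, whichever pseudo-enantiomer directs methanol to the carbonyl next to the (R)-carbon; MeOH, toluene, −50 °C) should give the hemiester (2S,3R)-4-methoxy-2,3-dimethyl-4-oxobutanoic acid F6. Oxalyl chloride with catalytic DMF gives the acid chloride methyl (2R,3S)-4-chloro-2,3-dimethyl-4-oxobutanoate F7. Pd(PPh3)4-catalysed acylation of arylzinc 5 with F7 (THF, 0 °C → rt) gives the keto ester methyl (2R,3S)-4-(3,4-dimethoxyphenyl)-2,3-dimethyl-4-oxobutanoate F8. L-Selectride reduction of F8 (THF, −78 °C) followed by acid treatment, with loss of methanol, returns to the route at lactone 8.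

Step 3. Hydride delivery may show poor facial selectivity, or the basic hydride may enolise the α-branched ketone and epimerise C3 of the acid. Fallback, setting out from keto acid 6 and returning at 8, in which the benzylic centre is set by stereoinvertive ring closure instead of by the reduction: NaBH4 (aq. NaOH/MeOH) and acidification give 8 together with its C5 epimer, the 4,5-cis lactone (3R,4S,5R)-5-(3,4-dimethoxyphenyl)-3,4-dimethyloxolan-2-one F9, and the two are separated by chromatography. F9 is saponified (LiOH, THF/H2O) to the hydroxy acid (2R,3S,4R)-4-(3,4-dimethoxyphenyl)-4-hydroxy-2,3-dimethylbutanoic acid F10. Intramolecular Mitsunobu lactonisation of F10 (PPh3, DIAD, THF, 0 °C) closes the ring with inversion at the benzylic carbinol carbon and returns to the route at 8.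

Further compounds
F1 | step 5 | (2RS,3R,4S,5S)-5-(3,4-dimethoxyphenyl)-3,4-dimethyloxolan-2-ol | COc1ccc([C@H]2OC(O)[C@H](C)[C@@H]2C)cc1OC
F2 | step 5 | 2-(benzyloxy)-5-bromo-1,3-dimethoxybenzene | COc1cc(Br)cc(OC)c1OCc1ccccc1
F3 | step 5 | [4-(benzyloxy)-3,5-dimethoxyphenyl]magnesium bromide | COc1cc([Mg]Br)cc(OC)c1OCc1ccccc1
F4 | step 5 | (1RS,2R,3S,4S)-1-[4-(benzyloxy)-3,5-dimethoxyphenyl]-4-(3,4-dimethoxyphenyl)-2,3-dimethylbutane-1,4-diol | COc1ccc([C@@H](O)[C@@H](C)[C@@H](C)C(O)c2cc(OC)c(OCc3ccccc3)c(OC)c2)cc1OC
F5 | step 5 | (2R,3R,4S,5S)-2-[4-(benzyloxy)-3,5-dimethoxyphenyl]-5-(3,4-dimethoxyphenyl)-3,4-dimethyloxolane | COc1ccc([C@H]2O[C@@H](c3cc(OC)c(OCc4ccccc4)c(OC)c3)[C@H](C)[C@@H]2C)cc1OC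
F6 | step 2 | (2S,3R)-4-methoxy-2,3-dimethyl-4-oxobutanoic acid | OC(=O)[C@@H](C)[C@@H](C)C(=O)OC
F7 | step 2 | methyl (2R,3S)-4-chloro-2,3-dimethyl-4-oxobutanoate | ClC(=O)[C@@H](C)[C@@H](C)C(=O)OC
F8 | step 2 | methyl (2R,3S)-4-(3,4-dimethoxyphenyl)-2,3-dimethyl-4-oxobutanoate | COc1ccc(C(=O)[C@@H](C)[C@@H](C)C(=O)OC)cc1OC
F9 | step 3 | (3R,4S,5R)-5-(3,4-dimethoxyphenyl)-3,4-dimethyloxolan-2-one | COc1ccc([C@@H]2OC(=O)[C@H](C)[C@@H]2C)cc1OC
F10 | step 3 | (2R,3S,4R)-4-(3,4-dimethoxyphenyl)-4-hydroxy-2,3-dimethylbutanoic acid | COc1ccc([C@H](O)[C@@H](C)[C@@H](C)C(=O)O)cc1OC
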